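**Plan**

- Retrosynthesis: the five benzyl ethers go last. One operation then cuts the aryl–O1'' and aryl–C4'' bonds of the 5,7-dioxygenated unit (unit 2, aryne insertion) and the aryl–O1 bond of the 7-oxygenated unit (unit 1, SNAr). Next comes the aryl–C4 bond of unit 1 (aryllithium acylation). The remaining chain C2–C3–C3''–C2'' with C4 and C4'' is a C2-symmetric bis-γ-lactone, cut at C3–C3'' into two molecules of one (S)-β-hydroxy ester.
- Forward: aryl ketone → β-keto ester → (S)-β-hydroxy ester → oxidative dimerisation to the dilactone (two temporary rings, each masking one carbinol oxygen and activating one acyl carbon) → one lactone opened by the ring A aryl of unit 1 → cascade that attaches ring A and closes ring C of unit 2 and closes ring C of unit 1 → hydrogenolysis.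
- Enabling feature: ring A of unit 2 carries its two ring C bonds on adjacent carbons, C8a'' (to O1'') and C4a'' (to C4''), the C5'' oxygen flanks C4a'', and O1'' and C4'' are 1,3-related on the chain. A 3,5-dialkoxybenzyne therefore takes O1'' at its carbon remote from the alkoxy group and delivers the carbanion beside that group onto C4'' through a six-membered transition state. Because C4'' is lactonised to O1 of unit 1, this acyl transfer releases the oxygen that closes ring C of unit 1.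
- Stereochemistry: C2 and C2'' come from one Noyori transfer hydrogenation and their C–O bonds are never broken. C3 and C3'' are set anti to them in the chelate-controlled coupling and, as ketone α-carbons in the product, sit in the thermodynamically preferred trans,trans arrangement.

Key step: step 7

Remark: flavanone locants are used for all intermediates (unit 1 = 7-oxygenated half, unprimed; unit 2 = 5,7-dioxygenated half, doubly primed); compounds 1, 6 and 9 are taken as purchasable.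

**Route**

Step 1
Reactants: 1 1-[4-(benzyloxy)phenyl]ethan-1-one
Product: 2 methyl 3-[4-(benzyloxy)phenyl]-3-oxopropanoate
Conditions: NaH, (MeO)2CO, THF, reflux; AcOH
Reagents that add atoms: dimethyl carbonate COC(=O)OC
Why: Claisen condensation of the methyl ketone enolate with dimethyl carbonate, driven by deprotonation of the β-keto ester formed; the benzyl ether is inert to NaH.

Step 2
Reactants: 2 methyl 3-[4-(benzyloxy)phenyl]-3-oxopropanoate
Product: 3 methyl (3S)-3-[4-(benzyloxy)phenyl]-3-hydroxypropanoate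
Conditions: RuCl[(S,S)-TsDPEN](p-cymene) (1 mol%), HCO2H/Et3N (5:2), DMF, 40 °C
Reagents that add atoms: none
Why: Noyori asymmetric transfer hydrogenation of an aryl β-keto ester, in which the (S,S)-ligand holds the aryl group against the η6-arene so that hydride should add to the face giving the (S)-carbinol, the centre that becomes C2 and C2''.

Step 3
Reactants: 3 methyl (3S)-3-[4-(benzyloxy)phenyl]-3-hydroxypropanoate (two molecules)
Product: 5 (3S,3aR,6S,6aR)-3,6-bis[4-(benzyloxy)phenyl]tetrahydro-1H,3H-furo[3,4-c]furan-1,4-dione, via diol diester 4 (not isolated)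
Conditions: LDA (2.2 equiv), THF, −78 to −20 °C; CuCl2 (1.1 equiv), DMF/THF, −78 °C to rt; aq NH4Cl; PPTS (cat.), PhMe, 60 °C
Reagents that add atoms: none
Why: Oxidative homocoupling of ester enolates, applied to the Fráter–Seebach dianion: one-electron oxidation by CuCl2 joins the two α-carbons, each on the face of its six-membered lithium chelate anti to the aryl group (the sense of Fráter–Seebach alkylation), which should give the C2-symmetric anti,anti dimer, and each γ-oxygen then lactonises onto the distal ester.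

Step 4
Reactants: 5 (3S,3aR,6S,6aR)-3,6-bis[4-(benzyloxy)phenyl]tetrahydro-1H,3H-furo[3,4-c]furan-1,4-dione; 6 4-(benzyloxy)-1-bromo-2-fluorobenzene
Product: 8 (3R,4R,5S)-4-[4-(benzyloxy)-2-fluorobenzoyl]-5-[4-(benzyloxy)phenyl]-3-{(S)-[4-(benzyloxy)phenyl](hydroxy)methyl}oxolan-2-one, via aryllithium 7 (not isolated)
Conditions: 6, n-BuLi, THF, −78 °C; cannulate into 5, THF, −78 °C; aq NH4Cl at −78 °C
Reagents that add atoms: none
Why: Bromine–lithium exchange followed by acyl substitution of a γ-lactone by the aryllithium; the tetrahedral lithium hemiketal persists at −78 °C so the aryl group adds once, the two lactones are homotopic so one product results, and no stereocentre is touched.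

Step 5
Reactants: 9 3,5-bis(benzyloxy)phenol
Product: 10 3,5-bis(benzyloxy)-2-bromophenol
Conditions: NBS, CH2Cl2, −78 °C to rt
Reagents that add atoms: N-bromosuccinimide O=C1CCC(=O)N1Br
Why: Electrophilic aromatic bromination at the position ortho to the hydroxyl and para to an ether oxygen, the position between the two benzyloxy groups being shielded.

Step 6
Reactants: 10 3,5-bis(benzyloxy)-2-bromophenol
Product: 13 3,5-bis(benzyloxy)-2-(trimethylsilyl)phenyl trifluoromethanesulfonate, via silyl ether 11 (not isolated), via C-silyl phenoxide 12 (not isolated)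
Conditions: (Me3Si)2NH, THF, 70 °C, concentrate; n-BuLi, THF, −100 to −80 °C; Tf2O, −100 °C to rt
Reagents that add atoms: hexamethyldisilazane C[Si](C)(C)N[Si](C)(C)C; trifluoromethanesulfonic anhydride O=S(=O)(OS(=O)(=O)C(F)(F)F)C(F)(F)F
Why: O-silylation, bromine–lithium exchange with retro-Brook rearrangement (1,3 O-to-C silyl shift) and triflation of the phenoxide, the standard entry to 2-silylaryl triflates.

Step 7
Reactants: 8 (3R,4R,5S)-4-[4-(benzyloxy)-2-fluorobenzoyl]-5-[4-(benzyloxy)phenyl]-3-{(S)-[4-(benzyloxy)phenyl](hydroxy)methyl}oxolan-2-one; 13 3,5-bis(benzyloxy)-2-(trimethylsilyl)phenyl trifluoromethanesulfonate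
Product: 16 (2S,2'S,3R,3'R)-5,7,7'-tris(benzyloxy)-2,2'-bis[4-(benzyloxy)phenyl]-2,2',3,3'-tetrahydro-4H,4'H-[3,3'-bichromene]-4,4'-dione, via aryne 14 (not isolated), via fluoro hydroxy diketone 15 (not isolated)
Conditions: 13 (1.2 equiv), CsF (4 equiv), THF, 65 °C; then Et3N, MeOH, rt
Reagents that add atoms: none
Why: Proposed new method: fluoride unmasks 3,5-bis(benzyloxy)benzyne 14, the only free hydroxyl of 8 (O1'') adds to the aryne carbon remote from the benzyloxy group, the aryl carbanion formed beside that group (C4a'') attacks the lactone carbonyl C4'', and the tetrahedral intermediate expels the lactone oxygen on C2, which displaces the ortho fluoride of the aroyl group by SNAr. The closest known reaction types are the aryne annulation of methyl salicylates to xanthones (O-arylation, then acyl substitution by the aryl anion), aryne insertion into the acyl C–C bond of β-keto esters, and SNAr closure of 2-fluorophenyl β-hydroxy ketones to chromanones. Ring C of unit 2 closes by 6-exo-trig attack of the carbanion on the lactone C=O with opening of the temporary γ-lactone, and ring C of unit 1 closes by six-membered addition–elimination at C8a with the Meisenheimer charge resting on the C4 ketone. No stereocentre is formed: C2 and C2'' keep their configuration because only O–aryl and acyl–O bonds change, and C3 and C3'' enter in, and as ketone α-carbons equilibrate under Et3N/MeOH towards, the trans,trans arrangement with both aryl groups and the inter-unit bond equatorial. Regioselectivity of the insertion is secured by the polarisation of the aryne by its 3-benzyloxy group, site selectivity by the second carbinol oxygen being masked as the lactone, and six- over seven-membered acyl transfer by the 1,3-relation of O1'' and C4''.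

Step 8
Reactants: 16 (2S,2'S,3R,3'R)-5,7,7'-tris(benzyloxy)-2,2'-bis[4-(benzyloxy)phenyl]-2,2',3,3'-tetrahydro-4H,4'H-[3,3'-bichromene]-4,4'-dione
Product: 17 (2S,2'S,3R,3'R)-5,7,7'-trihydroxy-2,2'-bis(4-hydroxyphenyl)-2,2',3,3'-tetrahydro-4H,4'H-[3,3'-bichromene]-4,4'-dione
Conditions: H2 (1 atm), 10% Pd/C, EtOAc/MeOH, rt
Reagents that add atoms: none
Why: Hydrogenolysis of the five aryl benzyl ethers over Pd/C under neutral conditions, which should leave the flavanone rings and the base-labile stereocentres untouched.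

**Compound list**

1 | 1-[4-(benzyloxy)phenyl]ethan-1-one | CC(=O)c1ccc(OCc2ccccc2)cc1 | starting material
2 | methyl 3-[4-(benzyloxy)phenyl]-3-oxopropanoate | COC(=O)CC(=O)c1ccc(OCc2ccccc2)cc1 | intermediate
3 | methyl (3S)-3-[4-(benzyloxy)phenyl]-3-hydroxypropanoate | COC(=O)C[C@H](O)c1ccc(OCc2ccccc2)cc1 | intermediate
4 | dimethyl (2R,3R)-2,3-bis{(S)-[4-(benzyloxy)phenyl](hydroxy)methyl}butanedioate | O[C@H](c1ccc(OCc2ccccc2)cc1)[C@H](C(=O)OC)[C@H]([C@H](O)c1ccc(OCc2ccccc2)cc1)C(=O)OC | intermediate (not isolated)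
5 | (3S,3aR,6S,6aR)-3,6-bis[4-(benzyloxy)phenyl]tetrahydro-1H,3H-furo[3,4-c]furan-1,4-dione (cis-fused bis-γ-lactone, each aryl cis to the neighbouring ring-fusion carbonyl branch) | O1[C@H](c2ccc(OCc3ccccc3)cc2)[C@@H]2C(=O)O[C@H](c3ccc(OCc4ccccc4)cc3)[C@@H]2C1=O | intermediate
6 | 4-(benzyloxy)-1-bromo-2-fluorobenzene | Brc1ccc(OCc2ccccc2)cc1F | starting material
7 | [4-(benzyloxy)-2-fluorophenyl]lithium | [Li]c1ccc(OCc2ccccc2)cc1F | intermediate (not isolated)
8 | (3R,4R,5S)-4-[4-(benzyloxy)-2-fluorobenzoyl]-5-[4-(benzyloxy)phenyl]-3-{(S)-[4-(benzyloxy)phenyl](hydroxy)methyl}oxolan-2-one | O1[C@H](c2ccc(OCc3ccccc3)cc2)[C@H](C(=O)c2ccc(OCc3ccccc3)cc2F)[C@H]([C@H](O)c2ccc(OCc3ccccc3)cc2)C1=O | intermediate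
9 | 3,5-bis(benzyloxy)phenol | Oc1cc(OCc2ccccc2)cc(OCc2ccccc2)c1 | starting material
10 | 3,5-bis(benzyloxy)-2-bromophenol | Oc1cc(OCc2ccccc2)cc(OCc2ccccc2)c1Br | intermediate
11 | [3,5-bis(benzyloxy)-2-bromophenoxy]trimethylsilane | C[Si](C)(C)Oc1cc(OCc2ccccc2)cc(OCc2ccccc2)c1Br | intermediate (not isolated)
12 | 3,5-bis(benzyloxy)-2-(trimethylsilyl)phenol (formed as its lithium phenoxide) | C[Si](C)(C)c1c(O)cc(OCc2ccccc2)cc1OCc1ccccc1 | intermediate (not isolated)
13 | 3,5-bis(benzyloxy)-2-(trimethylsilyl)phenyl trifluoromethanesulfonate | C[Si](C)(C)c1c(OS(=O)(=O)C(F)(F)F)cc(OCc2ccccc2)cc1OCc1ccccc1 | intermediate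
14 | 3,5-bis(benzyloxy)benzyne (1,2-didehydrobenzene with benzyloxy groups at C3 and C5) | C1#CC(OCc2ccccc2)=CC(OCc2ccccc2)=C1 | intermediate (not isolated)
15 | (2S,3R)-5,7-bis(benzyloxy)-3-{(1R,2S)-1-[4-(benzyloxy)-2-fluorobenzoyl]-2-[4-(benzyloxy)phenyl]-2-hydroxyethyl}-2-[4-(benzyloxy)phenyl]-2,3-dihydro-4H-chromen-4-one | O[C@H](c1ccc(OCc2ccccc2)cc1)[C@H](C(=O)c1ccc(OCc2ccccc2)cc1F)[C@H]1C(=O)c2c(OCc3ccccc3)cc(OCc3ccccc3)cc2O[C@@H]1c1ccc(OCc2ccccc2)cc1 | intermediate (not isolated)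
16 | (2S,2'S,3R,3'R)-5,7,7'-tris(benzyloxy)-2,2'-bis[4-(benzyloxy)phenyl]-2,2',3,3'-tetrahydro-4H,4'H-[3,3'-bichromene]-4,4'-dione | O=C1c2ccc(OCc3ccccc3)cc2O[C@H](c2ccc(OCc3ccccc3)cc2)[C@H]1[C@H]1C(=O)c2c(OCc3ccccc3)cc(OCc3ccccc3)cc2O[C@@H]1c1ccc(OCc2ccccc2)cc1 | intermediate
17 | (2S,2'S,3R,3'R)-5,7,7'-trihydroxy-2,2'-bis(4-hydroxyphenyl)-2,2',3,3'-tetrahydro-4H,4'H-[3,3'-bichromene]-4,4'-dione | O=C1c2ccc(O)cc2O[C@H](c2ccc(O)cc2)[C@H]1[C@H]1C(=O)c2c(O)cc(O)cc2O[C@@H]1c1ccc(O)cc1 | target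

**Count**

Total step count: 8. Longest linear sequence: 6 steps (1, 2, 3, 4, 7, 8).

**Steps most likely to fail**

Step 7. What may go wrong: protonation of the aryl carbanion before acyl transfer, retro-aldol loss of aldehyde from the caesium alkoxides, or O-arylation of the hemiketal form of 8. The fallback uses known reactions, sets out from 5 and returns at 16. 5-Fluororesorcinol is benzylated (BnBr, K2CO3, DMF) to 1,3-bis(benzyloxy)-5-fluorobenzene F1. F1 is brominated (NBS, MeCN) ortho to fluorine and para to a benzyloxy group to 1,5-bis(benzyloxy)-2-bromo-3-fluorobenzene F2, and F2 is converted by n-BuLi at −78 °C into [2,4-bis(benzyloxy)-6-fluorophenyl]lithium F3. Dilactone 5 is treated at −78 °C first with 7 and then, without work-up, with F3, so that each lactone is opened once. After NH4Cl this should give (2R,3R)-1-[2,4-bis(benzyloxy)-6-fluorophenyl]-4-[4-(benzyloxy)-2-fluorophenyl]-2,3-bis{(S)-[4-(benzyloxy)phenyl](hydroxy)methyl}butane-1,4-dione F4. K2CO3 in DMF at 60 °C then closes both pyranone rings by twofold SNAr to 16.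

Step 3. What may go wrong: incomplete oxidative coupling, chlorination of the enolate, or coupling on the wrong face with loss of C2 symmetry. The fallback sets out from 2 and returns at 16. The sodium enolate of 2 is dimerised with iodine (NaH, then 0.5 equiv I2, THF) to dimethyl 2,3-bis[4-(benzyloxy)benzoyl]butanedioate F5. Both aryl ketones are reduced under the conditions of step 2, with catalyst control at both carbinols and dynamic kinetic resolution of the labile α-carbons. The reduction product, taken to be dimethyl (2S,3S)-2,3-bis{(S)-[4-(benzyloxy)phenyl](hydroxy)methyl}butanedioate F6, should lactonise in the flask to the trans,cis,trans dilactone (3S,3aS,6S,6aS)-3,6-bis[4-(benzyloxy)phenyl]tetrahydro-1H,3H-furo[3,4-c]furan-1,4-dione F7, the ring-fusion epimer of 5. F7 is taken through the operations of step 4 to (3S,4S,5S)-4-[4-(benzyloxy)-2-fluorobenzoyl]-5-[4-(benzyloxy)phenyl]-3-{(S)-[4-(benzyloxy)phenyl](hydroxy)methyl}oxolan-2-one F8. In the operations of step 7, F8 should pass through (2S,3S)-5,7-bis(benzyloxy)-3-{(1S,2S)-1-[4-(benzyloxy)-2-fluorobenzoyl]-2-[4-(benzyloxy)phenyl]-2-hydroxyethyl}-2-[4-(benzyloxy)phenyl]-2,3-dihydro-4H-chromen-4-one F9 to the cis,cis biflavanone (2S,2'S,3S,3'S)-5,7,7'-tris(benzyloxy)-2,2'-bis[4-(benzyloxy)phenyl]-2,2',3,3'-tetrahydro-4H,4'H-[3,3'-bichromene]-4,4'-dione F10. The closing Et3N/MeOH stage epimerises both ketone α-carbons of F10 to the trans,trans isomer 16.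

Step 4. What may go wrong: opening of both equivalent lactones, or enolisation and β-elimination by the basic aryllithium. The fallback sets out from 4 (isolated by quenching step 3 cold, before the lactonisation stage) and returns at 8. Both hydroxyls are silylated (TBSOTf, 2,6-lutidine) to dimethyl (2R,3R)-2,3-bis{(S)-[4-(benzyloxy)phenyl][(tert-butyldimethylsilyl)oxy]methyl}butanedioate F11. The esters are saponified (LiOH, THF/H2O) to (2R,3R)-2,3-bis{(S)-[4-(benzyloxy)phenyl][(tert-butyldimethylsilyl)oxy]methyl}butanedioic acid F12. Dehydration (Ac2O, 60 °C) gives the C2-symmetric anhydride (3R,4R)-3,4-bis{(S)-[4-(benzyloxy)phenyl][(tert-butyldimethylsilyl)oxy]methyl}oxolane-2,5-dione F13. Aryllithium 7 adds once at −78 °C, because the carboxylate formed is inert, to give (2R,3R)-4-[4-(benzyloxy)-2-fluorophenyl]-2,3-bis{(S)-[4-(benzyloxy)phenyl][(tert-butyldimethylsilyl)oxy]methyl}-4-oxobutanoic acid F14. HF·pyridine removes both silyl groups to give (2R,3R)-4-[4-(benzyloxy)-2-fluorophenyl]-2,3-bis{(S)-[4-(benzyloxy)phenyl](hydroxy)methyl}-4-oxobutanoic acid F15, whose γ-hydroxy acid lactonises (EDC·HCl) to 8.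

**Further compounds**

F1 | step 7 | 1,3-bis(benzyloxy)-5-fluorobenzene | Fc1cc(OCc2ccccc2)cc(OCc2ccccc2)c1
F2 | step 7 | 1,5-bis(benzyloxy)-2-bromo-3-fluorobenzene | Brc1c(F)cc(OCc2ccccc2)cc1OCc1ccccc1
F3 | step 7 | [2,4-bis(benzyloxy)-6-fluorophenyl]lithium | [Li]c1c(F)cc(OCc2ccccc2)cc1OCc1ccccc1
F4 | step 7 | (2R,3R)-1-[2,4-bis(benzyloxy)-6-fluorophenyl]-4-[4-(benzyloxy)-2-fluorophenyl]-2,3-bis{(S)-[4-(benzyloxy)phenyl](hydroxy)methyl}butane-1,4-dione | O[C@H](c1ccc(OCc2ccccc2)cc1)[C@H](C(=O)c1ccc(OCc2ccccc2)cc1F)[C@H]([C@H](O)c1ccc(OCc2ccccc2)cc1)C(=O)c1c(F)cc(OCc2ccccc2)cc1OCc1ccccc1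
F5 | step 3 | dimethyl 2,3-bis[4-(benzyloxy)benzoyl]butanedioate | COC(=O)C(C(=O)c1ccc(OCc2ccccc2)cc1)C(C(=O)OC)C(=O)c1ccc(OCc2ccccc2)cc1
F6 | step 3 | dimethyl (2S,3S)-2,3-bis{(S)-[4-(benzyloxy)phenyl](hydroxy)methyl}butanedioate | O[C@H](c1ccc(OCc2ccccc2)cc1)[C@@H](C(=O)OC)[C@@H]([C@H](O)c1ccc(OCc2ccccc2)cc1)C(=O)OC
F7 | step 3 | (3S,3aS,6S,6aS)-3,6-bis[4-(benzyloxy)phenyl]tetrahydro-1H,3H-furo[3,4-c]furan-1,4-dione | O1[C@H](c2ccc(OCc3ccccc3)cc2)[C@H]2C(=O)O[C@H](c3ccc(OCc4ccccc4)cc3)[C@H]2C1=O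
F8 | step 3 | (3S,4S,5S)-4-[4-(benzyloxy)-2-fluorobenzoyl]-5-[4-(benzyloxy)phenyl]-3-{(S)-[4-(benzyloxy)phenyl](hydroxy)methyl}oxolan-2-one | O1[C@H](c2ccc(OCc3ccccc3)cc2)[C@@H](C(=O)c2ccc(OCc3ccccc3)cc2F)[C@@H]([C@H](O)c2ccc(OCc3ccccc3)cc2)C1=O
F9 | step 3 | (2S,3S)-5,7-bis(benzyloxy)-3-{(1S,2S)-1-[4-(benzyloxy)-2-fluorobenzoyl]-2-[4-(benzyloxy)phenyl]-2-hydroxyethyl}-2-[4-(benzyloxy)phenyl]-2,3-dihydro-4H-chromen-4-one | O[C@H](c1ccc(OCc2ccccc2)cc1)[C@@H](C(=O)c1ccc(OCc2ccccc2)cc1F)[C@@H]1C(=O)c2c(OCc3ccccc3)cc(OCc3ccccc3)cc2O[C@@H]1c1ccc(OCc2ccccc2)cc1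
F10 | step 3 | (2S,2'S,3S,3'S)-5,7,7'-tris(benzyloxy)-2,2'-bis[4-(benzyloxy)phenyl]-2,2',3,3'-tetrahydro-4H,4'H-[3,3'-bichromene]-4,4'-dione | O=C1c2ccc(OCc3ccccc3)cc2O[C@H](c2ccc(OCc3ccccc3)cc2)[C@@H]1[C@@H]1C(=O)c2c(OCc3ccccc3)cc(OCc3ccccc3)cc2O[C@@H]1c1ccc(OCc2ccccc2)cc1
F11 | step 4 | dimethyl (2R,3R)-2,3-bis{(S)-[4-(benzyloxy)phenyl][(tert-butyldimethylsilyl)oxy]methyl}butanedioate | CC(C)(C)[Si](C)(C)O[C@H](c1ccc(OCc2ccccc2)cc1)[C@H](C(=O)OC)[C@H]([C@H](O[Si](C)(C)C(C)(C)C)c1ccc(OCc2ccccc2)cc1)C(=O)OC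
F12 | step 4 | (2R,3R)-2,3-bis{(S)-[4-(benzyloxy)phenyl][(tert-butyldimethylsilyl)oxy]methyl}butanedioic acid | CC(C)(C)[Si](C)(C)O[C@H](c1ccc(OCc2ccccc2)cc1)[C@H](C(=O)O)[C@H]([C@H](O[Si](C)(C)C(C)(C)C)c1ccc(OCc2ccccc2)cc1)C(=O)O
F13 | step 4 | (3R,4R)-3,4-bis{(S)-[4-(benzyloxy)phenyl][(tert-butyldimethylsilyl)oxy]methyl}oxolane-2,5-dione | CC(C)(C)[Si](C)(C)O[C@H](c1ccc(OCc2ccccc2)cc1)[C@@H]1C(=O)OC(=O)[C@H]1[C@H](O[Si](C)(C)C(C)(C)C)c1ccc(OCc2ccccc2)cc1
F14 | step 4 | (2R,3R)-4-[4-(benzyloxy)-2-fluorophenyl]-2,3-bis{(S)-[4-(benzyloxy)phenyl][(tert-butyldimethylsilyl)oxy]methyl}-4-oxobutanoic acid | CC(C)(C)[Si](C)(C)O[C@H](c1ccc(OCc2ccccc2)cc1)[C@H](C(=O)c1ccc(OCc2ccccc2)cc1F)[C@H]([C@H](O[Si](C)(C)C(C)(C)C)c1ccc(OCc2ccccc2)cc1)C(=O)O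
F15 | step 4 | (2R,3R)-4-[4-(benzyloxy)-2-fluorophenyl]-2,3-bis{(S)-[4-(benzyloxy)phenyl](hydroxy)methyl}-4-oxobutanoic acid | O[C@H](c1ccc(OCc2ccccc2)cc1)[C@H](C(=O)c1ccc(OCc2ccccc2)cc1F)[C@H]([C@H](O)c1ccc(OCc2ccccc2)cc1)C(=O)O
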